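A small charge of substrate meets a larger one of coupling partner, and a scavenger stands by for the released group.

in all of them: substrate 1.0 M; coupling partner 1.30 M; time 25 h
- green: scavenger 1.20 M
- red: scavenger 1.80 M

1. part of the substrate that has reacted at the end, green
2. part of the substrate that has reacted at the end, red
3. what raising the concentration of scavenger from its lowest to its highest value here does to the part of the substrate that has reacted (changes below 5 percentage points count as none) (no change / it falls / it rises)

- released group is meant together with its idle adduct
- run time (green): 25 h

    substrate + coupling partner ⇌ product + released group (K1 = 12.9, k1 = 0.0459 M⁻¹ h⁻¹)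
    substrate + released group ⇌ idle adduct, settled at all times (K2 = 0.37 M⁻¹)
    scavenger + released group → scavenged by-product (k3 = 0.135 M⁻¹ h⁻¹)

I follow one released group at its fork. It can return onto product, at 0.00356 h⁻¹ even with the whole charge turned to product, or meet scavenger, at 0.162 h⁻¹ at the green charge. From these two rates I put its chance of being caught at 97.9 %, and I reckon with the forward step, whose rate holds no [scavenger]; the idle adduct I leave aside.

The curve of reacted substrate starts at a slope of 0.0597 M h⁻¹ and bends over with no knee, as [substrate] and [coupling partner] fall together. Each turning takes one of each, so with the idle adduct left aside their difference stays at 0.300 M. The ratio [coupling partner]/[substrate] therefore climbs exponentially from 1.30, at what I call the gap rate 0.0138 h⁻¹, the forward rate constant times that excess. [substrate] is then the excess divided by the ratio minus one.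

Reacted and unreacted substrate cross when the ratio reaches 1.60, at 15.1 h. At 25 h the ratio is 1.83, which gives 64.0 % reacted in green and in red alike. The level I expect ahead is the whole charge, substrate being the limiting reagent.

The forecast gives 63 % (58 % to 69 %) for green, 65 % (60 % to 71 %) for red and no change, on this ground: “More scavenger only trims the small amount of substrate held as adduct”.

The simulation gives 64.2 % for green and 63.9 % for red, a shift of −0.28 percentage points, so no change, beside my 64.0 %.

Now the red flask read at 15 h, close to my crossing at 15.1 h. The gap rate 0.0138 h⁻¹ carries the ratio to 1.60, so I expect 49.9 % reacted. The flask shows 50.8 %. Of the substrate charged, 2.11 % sits as idle adduct, 49.2 % as substrate and 48.7 % as product.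

(The numbers are invented; the flask was simulated.)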